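**Plan**

- Retrosynthesis: the C10 methyl is read as a reduced carboxyl, so the C10–C11 bond becomes the retron of an ester-enolate Claisen rearrangement. It is cut to a C1–C10 acid (carboxyl = future C10 methyl) and a C11–C24 bis-allylic alcohol with oxygen on C13. The acid is cut at C6=C7 (Wittig), C8=C9 (Still–Gennari), C2=C3 (ring-closing metathesis) and C4–C5 (crotylboration); the alcohol at C12–C13 (vinyl addition), C14=C15 (cross-metathesis), C16–C17 and C18–C19 (aldols) and C20–C21 (alkylation).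
- Enabling feature: C10–C11 is the middle bond of the 1,5-diene C8=C9–C10–C11–C12=C13, C10 carries a one-carbon branch, and C13 lies between C12 and the C14=C15 alkene. An O–C13 ester of the C10 acid can therefore rearrange through its free vinyl arm (C11=C12) to give the C10–C11 bond, the C10 centre and the conjugated (12E,14E)-diene together.
- Forward order: the dihydropyran ring (O, C1–C5; the only ring) is closed by metathesis and carried as its isopropyl lactol acetal; the C6–C9 diene is added by Wittig reaction; the right chain is grown from C24 westward; esterification joins the halves and the Ireland–Claisen step converts the C13–O link into the C10–C11 link; then CO2H is reduced to CH3, followed by oxidations and desilylation.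
- Stereochemistry: C4/C5 from reagent-controlled (Z)-crotylboration; C20, C18/C19 and C16 (with temporary C17) from oxazolidinone auxiliaries; temporary C13 from catalytic asymmetric vinylation; C10 from C13 by chair transfer. Alkene geometry: 8Z Still–Gennari, 6E ylide, 12E Claisen, 14E metathesis, 22E SeO2 oxidation.

Key step: step 34

Remark: atom numbers are those of kazusamycin A (C1 lactone carbonyl to C24 carboxyl carbon); TBS = tert-butyldimethylsilyl, TES = triethylsilyl; the reagent antipodes in steps 6 and 32 are assigned from the usual facial-selectivity models for these reagents.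

**Fragment A (C1–C10 acid)**

Step 1
Reactants: 1 methyl bis(2,2,2-trifluoroethyl)phosphonoacetate
Product: 2 methyl 2-[bis(2,2,2-trifluoroethoxy)phosphoryl]butanoate (racemic)
Conditions: KOt-Bu, THF, 0 °C; EtI, 0 °C → rt
Reagents that add atoms: iodoethane CCI
Why: C-alkylation of the stabilised phosphonoacetate anion with a primary iodide (no stereocentre of consequence, the α-carbon becomes sp2 in step 2).

Step 2
Reactants: 2 methyl 2-[bis(2,2,2-trifluoroethoxy)phosphoryl]butanoate; 3 3-(tert-butyldimethylsilyloxy)propanal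
Product: 4 methyl (Z)-5-(tert-butyldimethylsilyloxy)-2-ethylpent-2-enoate
Conditions: KN(SiMe3)2, 18-crown-6, THF, −78 °C
Reagents that add atoms: none
Why: Still–Gennari olefination, whose fast elimination from the kinetic adduct should give the (Z)-enoate, that is the ester carbon (future C7) cis to C10 as the 8Z alkene requires.

Step 3
Reactants: 4 methyl (Z)-5-(tert-butyldimethylsilyloxy)-2-ethylpent-2-enoate
Product: 5 (Z)-5-(tert-butyldimethylsilyloxy)-2-ethylpent-2-en-1-ol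
Conditions: i-Bu2AlH, CH2Cl2, −78 °C; aq. KNaC4H4O6 (potassium sodium tartrate)
Reagents that add atoms: none
Why: 1,2-reduction of an enoate to the allylic alcohol with i-Bu2AlH, which leaves the alkene geometry and the silyl ether untouched.

Step 4
Reactants: 5 (Z)-5-(tert-butyldimethylsilyloxy)-2-ethylpent-2-en-1-ol
Product: 6 (Z)-1-bromo-5-(tert-butyldimethylsilyloxy)-2-ethylpent-2-ene
Conditions: CBr4, PPh3, CH2Cl2, 0 °C
Reagents that add atoms: carbon tetrabromide BrC(Br)(Br)Br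
Why: Appel bromination of a primary allylic alcohol under neutral conditions, without allylic transposition.

Step 5
Reactants: 6 (Z)-1-bromo-5-(tert-butyldimethylsilyloxy)-2-ethylpent-2-ene
Product: 7 tributyl[(Z)-5-(tert-butyldimethylsilyloxy)-2-ethylpent-2-enyl]phosphonium bromide
Conditions: PBu3, MeCN, rt
Reagents that add atoms: tributylphosphine CCCCP(CCCC)CCCC
Why: SN2 quaternisation of tributylphosphine by the primary allylic bromide gives the salt for an E-selective Wittig reaction.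

Step 6
Reactants: 8 (tert-butyldimethylsilyloxy)acetaldehyde
Product: 9 (2R,3S)-1-(tert-butyldimethylsilyloxy)-3-methylpent-4-en-2-ol
Conditions: cis-but-2-ene, KOt-Bu, n-BuLi, THF, −78 → −45 °C; (+)-Ipc2BOMe, −78 °C; BF3·OEt2; 8, −78 °C; NaOH, H2O2, 0 °C → rt
Reagents that add atoms: cis-but-2-ene C/C=C\C (delivered as the (Z)-crotylborane formed in the flask)
Why: Brown asymmetric crotylboration through a chair Zimmerman–Traxler transition state, in which the (Z)-crotyl geometry sets the C4/C5 syn relation and the isopinocampheyl groups select the aldehyde face (C5 R, C4 S in this compound).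

Step 7
Reactants: 9 (2R,3S)-1-(tert-butyldimethylsilyloxy)-3-methylpent-4-en-2-ol
Product: 10 (2R,3S)-1-(tert-butyldimethylsilyloxy)-3-methylpent-4-en-2-yl acrylate
Conditions: acryloyl chloride, i-Pr2NEt, DMAP (cat.), CH2Cl2, 0 °C
Reagents that add atoms: acryloyl chloride C=CC(=O)Cl
Why: acylation of the secondary alcohol installs C1–C3 as the acrylate needed for ring closure.

Step 8
Reactants: 10 (2R,3S)-1-(tert-butyldimethylsilyloxy)-3-methylpent-4-en-2-yl acrylate
Product: 11 (5S,6R)-6-[(tert-butyldimethylsilyloxy)methyl]-5-methyl-5,6-dihydro-2H-pyran-2-one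
Conditions: second-generation Grubbs catalyst RuCl2(=CHPh)(PCy3)(H2IMes) (5 mol %), CH2Cl2, 40 °C
Reagents that add atoms: none
Why: ring-closing metathesis of an acrylate with a terminal alkene closes the six-membered unsaturated lactone (C2=C3) with loss of ethene and without touching C4 or C5.

Step 9
Reactants: 11 (5S,6R)-6-[(tert-butyldimethylsilyloxy)methyl]-5-methyl-5,6-dihydro-2H-pyran-2-one
Product: 13 tert-butyl{[(2R,3S,6R)-6-isopropoxy-3-methyl-3,6-dihydro-2H-pyran-2-yl]methoxy}dimethylsilane, via lactol 12 (not isolated)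
Conditions: i-Bu2AlH, CH2Cl2, −78 °C; then i-PrOH, PPTS (cat.), rt
Reagents that add atoms: propan-2-ol CC(C)O
Why: 1,2-reduction of the lactone to the lactol and acid-catalysed acetal formation through the allylic oxocarbenium ion mask the base- and hydride-sensitive lactone, the axial (2,6-trans) isopropoxy anomer being expected from the anomeric effect.

Step 10
Reactants: 13 tert-butyl{[(2R,3S,6R)-6-isopropoxy-3-methyl-3,6-dihydro-2H-pyran-2-yl]methoxy}dimethylsilane
Product: 14 [(2R,3S,6R)-6-isopropoxy-3-methyl-3,6-dihydro-2H-pyran-2-yl]methanol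
Conditions: Bu4NF, THF, 0 °C → rt
Reagents that add atoms: none
Why: fluoride cleavage of the primary silyl ether, to which the acetal is inert.

Step 11
Reactants: 14 [(2R,3S,6R)-6-isopropoxy-3-methyl-3,6-dihydro-2H-pyran-2-yl]methanol
Product: 15 (2R,3S,6R)-6-isopropoxy-3-methyl-3,6-dihydro-2H-pyran-2-carbaldehyde
Conditions: Dess–Martin periodinane, pyridine, CH2Cl2, 0 °C → rt (used at once)
Reagents that add atoms: none
Why: buffered Dess–Martin oxidation gives the α-alkoxy aldehyde (C6) without acid that would open the acetal or base that would epimerise C5.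

Step 12
Reactants: 7 tributyl[(Z)-5-(tert-butyldimethylsilyloxy)-2-ethylpent-2-enyl]phosphonium bromide; 15 (2R,3S,6R)-6-isopropoxy-3-methyl-3,6-dihydro-2H-pyran-2-carbaldehyde
Product: 16 tert-butyl{[(3Z,5E)-4-ethyl-6-[(2S,3S,6R)-6-isopropoxy-3-methyl-3,6-dihydro-2H-pyran-2-yl]hexa-3,5-dienyl]oxy}dimethylsilane
Conditions: KOt-Bu, toluene, 0 °C; then 15, −78 °C → rt
Reagents that add atoms: none
Why: Wittig olefination with a semi-stabilised allylic tributylphosphonium ylide, which should give the new C6=C7 bond as E while the 8Z alkene of the ylide is carried through unchanged.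

Step 13
Reactants: 16 tert-butyl{[(3Z,5E)-4-ethyl-6-[(2S,3S,6R)-6-isopropoxy-3-methyl-3,6-dihydro-2H-pyran-2-yl]hexa-3,5-dienyl]oxy}dimethylsilane
Product: 17 (3Z,5E)-4-ethyl-6-[(2S,3S,6R)-6-isopropoxy-3-methyl-3,6-dihydro-2H-pyran-2-yl]hexa-3,5-dien-1-ol
Conditions: Bu4NF, THF, 0 °C → rt
Reagents that add atoms: none
Why: fluoride desilylation of the primary TBS ether frees the carbon that becomes the carboxyl (and finally the C10 methyl).

Step 14
Reactants: 17 (3Z,5E)-4-ethyl-6-[(2S,3S,6R)-6-isopropoxy-3-methyl-3,6-dihydro-2H-pyran-2-yl]hexa-3,5-dien-1-ol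
Product: 18 (3Z,5E)-4-ethyl-6-[(2S,3S,6R)-6-isopropoxy-3-methyl-3,6-dihydro-2H-pyran-2-yl]hexa-3,5-dienal
Conditions: Dess–Martin periodinane, pyridine, CH2Cl2, 0 °C (crude aldehyde used at once)
Reagents that add atoms: none
Why: buffered Dess–Martin oxidation of the homoallylic alcohol at low temperature is expected to give the β,γ-unsaturated aldehyde without migration of the diene into conjugation.

Step 15
Reactants: 18 (3Z,5E)-4-ethyl-6-[(2S,3S,6R)-6-isopropoxy-3-methyl-3,6-dihydro-2H-pyran-2-yl]hexa-3,5-dienal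
Product: 19 (3Z,5E)-4-ethyl-6-[(2S,3S,6R)-6-isopropoxy-3-methyl-3,6-dihydro-2H-pyran-2-yl]hexa-3,5-dienoic acid (fragment A)
Conditions: NaClO2, NaH2PO4, 2-methylbut-2-ene, t-BuOH/H2O, 0 °C
Reagents that add atoms: sodium chlorite [Na+].[O-]Cl=O
Why: Pinnick oxidation converts the aldehyde into the acid under weakly acidic buffered conditions that the diene (hypochlorite scavenged) and, at 0 °C, the lactol acetal should tolerate.

**Fragment B (C11–C24 alcohol)**

Step 16
Reactants: 20 3-methylbut-2-en-1-ol (prenol)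
Product: 21 tert-butyldimethyl(3-methylbut-2-enyloxy)silane
Conditions: TBSCl, imidazole, CH2Cl2, rt
Reagents that add atoms: tert-butyldimethylsilyl chloride CC(C)(C)[Si](C)(C)Cl
Why: standard silylation protects the future C24 oxygen for the whole sequence.

Step 17
Reactants: 21 tert-butyldimethyl(3-methylbut-2-enyloxy)silane
Product: 22 (E)-4-(tert-butyldimethylsilyloxy)-2-methylbut-2-en-1-ol
Conditions: SeO2 (0.3 equiv), t-BuOOH, salicylic acid (0.1 equiv), CH2Cl2, rt
Reagents that add atoms: selenium dioxide O=[Se]=O (catalytic oxygen carrier); tert-butyl hydroperoxide CC(C)(C)OO (terminal oxygen source)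
Why: allylic oxidation by an ene reaction and [2,3]-shift of the allylseleninic acid, which is known to take the (E)-methyl group of a trisubstituted alkene and so fixes the 22E geometry.

Step 18
Reactants: 22 (E)-4-(tert-butyldimethylsilyloxy)-2-methylbut-2-en-1-ol
Product: 23 (E)-1-bromo-4-(tert-butyldimethylsilyloxy)-2-methylbut-2-ene
Conditions: CBr4, PPh3, CH2Cl2, −20 °C
Reagents that add atoms: carbon tetrabromide BrC(Br)(Br)Br
Why: Appel bromination of the primary allylic alcohol without transposition gives the C21 electrophile.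

Step 19
Reactants: 23 (E)-1-bromo-4-(tert-butyldimethylsilyloxy)-2-methylbut-2-ene; 24 (R)-4-benzyl-3-propionyloxazolidin-2-one
Product: 25 (R)-4-benzyl-3-[(2S,4E)-6-(tert-butyldimethylsilyloxy)-2,4-dimethylhex-4-enoyl]oxazolidin-2-one
Conditions: NaN(SiMe3)2, THF, −78 °C; then 23, −78 → −40 °C
Reagents that add atoms: none
Why: Evans asymmetric alkylation, in which the chelated (Z)-sodium enolate is alkylated by the allylic bromide on the face away from the benzyl group, setting C20.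

Step 20
Reactants: 25 (R)-4-benzyl-3-[(2S,4E)-6-(tert-butyldimethylsilyloxy)-2,4-dimethylhex-4-enoyl]oxazolidin-2-one
Product: 26 (2S,4E)-6-(tert-butyldimethylsilyloxy)-2,4-dimethylhex-4-en-1-ol
Conditions: LiBH4, H2O (1.1 equiv), Et2O, 0 °C
Reagents that add atoms: none
Why: reductive removal of the oxazolidinone gives the primary alcohol (C19) without epimerising C20.

Step 21
Reactants: 26 (2S,4E)-6-(tert-butyldimethylsilyloxy)-2,4-dimethylhex-4-en-1-ol
Product: 27 (2S,4E)-6-(tert-butyldimethylsilyloxy)-2,4-dimethylhex-4-enal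
Conditions: Dess–Martin periodinane, pyridine, CH2Cl2, 0 °C → rt
Reagents that add atoms: none
Why: neutral Dess–Martin oxidation gives the α-methyl aldehyde without racemisation.

Step 22
Reactants: 27 (2S,4E)-6-(tert-butyldimethylsilyloxy)-2,4-dimethylhex-4-enal; 28 (S)-4-benzyl-3-propionyloxazolidin-2-one
Product: 29 (S)-4-benzyl-3-[(2S,3R,4S,6E)-8-(tert-butyldimethylsilyloxy)-3-hydroxy-2,4,6-trimethyloct-6-enoyl]oxazolidin-2-one
Conditions: Bu2BOTf, i-Pr2NEt, CH2Cl2, −78 → 0 °C; 27, −78 → 0 °C; pH 7 buffer (KH2PO4/Na2HPO4), MeOH, H2O2, 0 °C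
Reagents that add atoms: none
Why: Evans syn-aldol reaction, in which the (Z)-boron enolate adds through a chair Zimmerman–Traxler transition state on the face dictated by the (S)-benzyl auxiliary, setting C18 and C19 (18,19-syn and, by reagent control over the C20 centre, 19,20-syn).

Step 23
Reactants: 29 (S)-4-benzyl-3-[(2S,3R,4S,6E)-8-(tert-butyldimethylsilyloxy)-3-hydroxy-2,4,6-trimethyloct-6-enoyl]oxazolidin-2-one
Product: 30 (S)-4-benzyl-3-[(2S,3R,4S,6E)-3,8-bis(tert-butyldimethylsilyloxy)-2,4,6-trimethyloct-6-enoyl]oxazolidin-2-one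
Conditions: TBSOTf, 2,6-lutidine, CH2Cl2, −78 → 0 °C
Reagents that add atoms: tert-butyldimethylsilyl triflate CC(C)(C)[Si](C)(C)OS(=O)(=O)C(F)(F)F
Why: silylation of the hindered C19 hydroxyl with the silyl triflate blocks retro-aldol cleavage and protects C19 to the end.

Step 24
Reactants: 30 (S)-4-benzyl-3-[(2S,3R,4S,6E)-3,8-bis(tert-butyldimethylsilyloxy)-2,4,6-trimethyloct-6-enoyl]oxazolidin-2-one
Product: 31 (2R,3R,4S,6E)-3,8-bis(tert-butyldimethylsilyloxy)-2,4,6-trimethyloct-6-en-1-ol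
Conditions: LiBH4, H2O (1.1 equiv), Et2O, 0 °C
Reagents that add atoms: none
Why: reductive cleavage of the auxiliary gives the C17 primary alcohol (the descriptor at C18 changes only through priorities).

Step 25
Reactants: 31 (2R,3R,4S,6E)-3,8-bis(tert-butyldimethylsilyloxy)-2,4,6-trimethyloct-6-en-1-ol
Product: 32 (2S,3R,4S,6E)-3,8-bis(tert-butyldimethylsilyloxy)-2,4,6-trimethyloct-6-enal
Conditions: Dess–Martin periodinane, pyridine, CH2Cl2, 0 °C → rt
Reagents that add atoms: none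
Why: neutral Dess–Martin oxidation gives the C17 aldehyde without epimerisation at C18 or β-elimination of the C19 silyloxy group.

Step 26
Reactants: 33 (R)-4-benzyloxazolidin-2-one
Product: 34 (R)-4-benzyl-3-[(E)-but-2-enoyl]oxazolidin-2-one
Conditions: n-BuLi, THF, −78 °C; (E)-but-2-enoyl chloride, −78 → 0 °C
Reagents that add atoms: (E)-but-2-enoyl chloride C/C=C/C(=O)Cl
Why: N-acylation of the lithiated oxazolidinone gives the crotonyl imide for the dienolate aldol reaction.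

Step 27
Reactants: 32 (2S,3R,4S,6E)-3,8-bis(tert-butyldimethylsilyloxy)-2,4,6-trimethyloct-6-enal; 34 (R)-4-benzyl-3-[(E)-but-2-enoyl]oxazolidin-2-one
Product: 35 (R)-4-benzyl-3-[(2R,3S,4R,5R,6S,8E)-5,10-bis(tert-butyldimethylsilyloxy)-2-ethenyl-3-hydroxy-4,6,8-trimethyldec-8-enoyl]oxazolidin-2-one
Conditions: Bu2BOTf, Et3N, CH2Cl2, −78 → 0 °C; 32, −78 → 0 °C; pH 7 buffer (KH2PO4/Na2HPO4), MeOH, H2O2, 0 °C
Reagents that add atoms: none
Why: Evans aldol reaction of the boron dienolate formed by γ-deprotonation of the crotonyl imide, which reacts at its α-carbon through a chair transition state so that the (R)-auxiliary sets C16 (vinyl-bearing) and the temporary C17 carbinol (16,17-syn) by reagent control.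

Step 28
Reactants: 35 (R)-4-benzyl-3-[(2R,3S,4R,5R,6S,8E)-5,10-bis(tert-butyldimethylsilyloxy)-2-ethenyl-3-hydroxy-4,6,8-trimethyldec-8-enoyl]oxazolidin-2-one
Product: 36 (2S,3R,4R,5R,6S,8E)-5,10-bis(tert-butyldimethylsilyloxy)-2-ethenyl-4,6,8-trimethyldec-8-ene-1,3-diol
Conditions: LiBH4, H2O (1.1 equiv), Et2O, 0 °C
Reagents that add atoms: none
Why: reductive removal of the auxiliary turns the imide carbonyl into the kazusamycin hydroxymethyl group on C16.

Step 29
Reactants: 36 (2S,3R,4R,5R,6S,8E)-5,10-bis(tert-butyldimethylsilyloxy)-2-ethenyl-4,6,8-trimethyldec-8-ene-1,3-diol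
Product: 37 (2S,3R,4R,5R,6S,8E)-1,5,10-tris(tert-butyldimethylsilyloxy)-2-ethenyl-4,6,8-trimethyldec-8-en-3-ol
Conditions: TBSCl (1.1 equiv), imidazole, CH2Cl2, 0 °C
Reagents that add atoms: tert-butyldimethylsilyl chloride CC(C)(C)[Si](C)(C)Cl
Why: the primary hydroxyl is silylated much faster than the hindered C17 hydroxyl, which differentiates the two.

Step 30
Reactants: 37 (2S,3R,4R,5R,6S,8E)-1,5,10-tris(tert-butyldimethylsilyloxy)-2-ethenyl-4,6,8-trimethyldec-8-en-3-ol
Product: 38 triethylsilyl ether of 37 at C17 (C15–C24 segment with terminal C15 vinyl, 16-CH2OTBS, 17-OTES, 19-OTBS, 24-OTBS)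
Conditions: TESOTf, 2,6-lutidine, CH2Cl2, −78 °C
Reagents that add atoms: triethylsilyl triflate CC[Si](CC)(CC)OS(=O)(=O)C(F)(F)F
Why: the C17 oxygen, which must later become the ketone, receives the one silyl group that mild acid removes in the presence of the TBS ethers.

Step 31
Reactants: 38 triethylsilyl ether of 37 at C17
Product: 39 (14E,22E)-C13–C24 enal (2-methyl-2-enal with CHO = C13, 16-CH2OTBS, 17-OTES, 19-OTBS, 24-OTBS)
Conditions: methacrolein (10 equiv), second-generation Hoveyda–Grubbs catalyst RuCl2(=CH-C6H4-2-O-i-Pr)(H2IMes) (5–10 mol %), CH2Cl2, 40 °C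
Reagents that add atoms: methacrolein CC(=C)C=O
Why: olefin cross-metathesis of the terminal vinyl group with excess methacrolein gives the thermodynamically favoured (E)-trisubstituted enal, the trisubstituted C22=C23 alkene being unreactive.

Step 32
Reactants: 39 (14E,22E)-C13–C24 enal
Product: 40 fragment B, (13S,14E,22E)-C11–C24 bis-allylic alcohol (vinyl and OH on C13, 16-CH2OTBS, 17-OTES, 19-OTBS, 24-OTBS)
Conditions: (CH2=CH)2Zn (salt-free, 1.5 equiv), (−)-MIB [(2S)-3-exo-morpholinoisoborneol] (10 mol %), toluene, −20 → 0 °C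
Reagents that add atoms: divinylzinc C=C[Zn]C=C
Why: amino-alcohol-catalysed enantioselective addition of a vinylzinc reagent to an aldehyde, in which the chiral zinc alkoxide catalyst, not the remote substrate centres, directs the vinyl group to the Si face of the enal and sets the temporary C13 centre (S).

**Union and endgame**

Step 33
Reactants: 19 (3Z,5E)-4-ethyl-6-[(2S,3S,6R)-6-isopropoxy-3-methyl-3,6-dihydro-2H-pyran-2-yl]hexa-3,5-dienoic acid; 40 fragment B bis-allylic alcohol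
Product: 41 ester of acid 19 with the C13 hydroxyl of 40
Conditions: N,N'-diisopropylcarbodiimide, DMAP (0.2 equiv), CH2Cl2, 0 °C
Reagents that add atoms: none
Why: Steglich esterification at 0 °C joins the halves through the C13 oxygen with retention at C13 and, with little DMAP at low temperature, without moving the β,γ-diene of the acyl part into conjugation.

Step 34
Reactants: 41 ester of acid 19 with the C13 hydroxyl of 40
Product: 44 coupled C1–C24 acid bearing CO2H on C10 in place of the methyl, via silyl ketene acetal 42 (not isolated), via trimethylsilyl ester 43 (not isolated)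
Conditions: LiN(i-Pr)2 (1.2 equiv), Me3SiCl/Et3N, THF, −78 °C → 20 °C; aq. NH4Cl
Reagents that add atoms: chlorotrimethylsilane C[Si](C)(C)Cl (its silyl group stays only in 42 and 43)
Why: Ireland–Claisen rearrangement: LiN(i-Pr)2 removes a C10 proton of 41 (α to the ester and allylic to C8=C9), Me3SiCl traps the enolate as ketene acetal 42, and 42 undergoes a concerted [3,3] shift in which the C13–O bond breaks while C10 bonds to C11, giving silyl ester 43 and, on aqueous work-up, acid 44; the closest known reaction type is the ester-enolate Claisen rearrangement of bis-allylic (divinylcarbinyl) esters. No ring is closed, the only cyclic array being the six-membered chair transition state (C10, ester carbon, O, C13, C12, C11). The new stereocentre C10 is controlled by that chair, in which the C14 alkenyl group on C13 (13S) is equatorial and the C9 substituent of the ketene acetal, cis to the C13–O oxygen after kinetic enolisation in THF, is axial, so that C11 is delivered to the face of C10 that corresponds to the target configuration once CO2H has become CH3. The same equatorial preference makes the new C12=C13 bond E. Selectivity between the two allyl arms of C13 is needed, and the unsubstituted C11 terminus of the vinyl arm is far less hindered than C15 and its use leaves the C12–C15 diene conjugated, so this arm should react. The step is kept at or below room temperature so that the (Z)-triene unit of 42 does not electrocyclise.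

Step 35
Reactants: 44 coupled C1–C24 acid bearing CO2H on C10
Product: 45 C10 hydroxymethyl compound (CH2OH in place of the C10 methyl)
Conditions: LiAlH4, Et2O, 0 °C → rt
Reagents that add atoms: none
Why: hydride reduction of the only carbonyl group in the molecule (silyl ethers and the acetal are inert) without touching the C10 centre.

Step 36
Reactants: 45 C10 hydroxymethyl compound
Product: 46 C10 (methanesulfonyloxy)methyl compound
Conditions: MsCl, Et3N, CH2Cl2, 0 °C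
Reagents that add atoms: methanesulfonyl chloride CS(=O)(=O)Cl
Why: sulfonylation of the only free hydroxyl activates the primary carbon for hydride displacement.

Step 37
Reactants: 46 C10 (methanesulfonyloxy)methyl compound
Product: 47 C10 methyl compound (protected kazusamycin skeleton: 1-O-isopropyl lactol acetal, 16-CH2OTBS, 17-OTES, 19-OTBS, 24-OTBS)
Conditions: LiBHEt3, THF, 0 °C → rt
Reagents that add atoms: none
Why: SN2 displacement of the primary mesylate by LiBHEt3 turns the former carboxyl carbon into the C10 methyl group with the C10 configuration untouched.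

Step 38
Reactants: 47 C10 methyl compound
Product: 48 lactol with free C17 hydroxyl (anomer mixture; 16-CH2OTBS, 19-OTBS, 24-OTBS)
Conditions: AcOH–THF–H2O (3:1:1), 0 °C → rt, stopped when the triethylsilyl ether is consumed
Reagents that add atoms: water O
Why: mild aqueous acid hydrolyses the allylic lactol acetal through its stabilised oxocarbenium ion and cleaves the triethylsilyl ether much faster than the TBS ethers.

Step 39
Reactants: 48 lactol with free C17 hydroxyl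
Product: 49 δ-lactone C17 ketone (16-CH2OTBS, 19-OTBS, 24-OTBS)
Conditions: Dess–Martin periodinane (3 equiv), pyridine, CH2Cl2, 0 °C → rt
Reagents that add atoms: none
Why: buffered Dess–Martin oxidation converts the lactol into the unsaturated lactone and the C17 carbinol into the ketone in one operation, under conditions too mild to epimerise C16 or move the C14=C15 alkene into conjugation.

Step 40
Reactants: 49 δ-lactone C17 ketone
Product: 50 kazusamycin A C24 alcohol (CH2OH in place of CO2H)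
Conditions: HF·pyridine, pyridine, THF, 0 °C → rt
Reagents that add atoms: none
Why: buffered fluoride removes the three TBS groups without base, which the β-hydroxy ketone and the lactone would not tolerate.

Step 41
Reactants: 50 kazusamycin A C24 alcohol
Product: 51 kazusamycin A C24 aldehyde
Conditions: MnO2, CH2Cl2, rt
Reagents that add atoms: none
Why: MnO2 oxidises only the allylic primary alcohol (C24) and leaves the saturated C16 hydroxymethyl and C19 hydroxyl groups untouched.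

Step 42
Reactants: 51 kazusamycin A C24 aldehyde
Product: 52 kazusamycin A
Conditions: NaClO2, NaH2PO4, 2-methylbut-2-ene, t-BuOH/H2O, 0 °C
Reagents that add atoms: sodium chlorite [Na+].[O-]Cl=O
Why: Pinnick oxidation converts the enal into the (22E)-enoic acid in the presence of free hydroxyls, ketone, lactone and polyene.

**Compound list**

1 | methyl bis(2,2,2-trifluoroethyl)phosphonoacetate | COC(=O)CP(=O)(OCC(F)(F)F)OCC(F)(F)F | starting material
2 | methyl 2-[bis(2,2,2-trifluoroethoxy)phosphoryl]butanoate (racemic) | CCC(C(=O)OC)P(=O)(OCC(F)(F)F)OCC(F)(F)F | intermediate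
3 | 3-(tert-butyldimethylsilyloxy)propanal | O=CCCO[Si](C)(C)C(C)(C)C | starting material
4 | methyl (Z)-5-(tert-butyldimethylsilyloxy)-2-ethylpent-2-enoate | CC/C(=C/CCO[Si](C)(C)C(C)(C)C)C(=O)OC | intermediate
5 | (Z)-5-(tert-butyldimethylsilyloxy)-2-ethylpent-2-en-1-ol | CC/C(=C/CCO[Si](C)(C)C(C)(C)C)CO | intermediate
6 | (Z)-1-bromo-5-(tert-butyldimethylsilyloxy)-2-ethylpent-2-ene | CC/C(=C/CCO[Si](C)(C)C(C)(C)C)CBr | intermediate
7 | tributyl[(Z)-5-(tert-butyldimethylsilyloxy)-2-ethylpent-2-enyl]phosphonium bromide | CC/C(=C/CCO[Si](C)(C)C(C)(C)C)C[P+](CCCC)(CCCC)CCCC.[Br-] | intermediate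
8 | (tert-butyldimethylsilyloxy)acetaldehyde | O=CCO[Si](C)(C)C(C)(C)C | starting material
9 | (2R,3S)-1-(tert-butyldimethylsilyloxy)-3-methylpent-4-en-2-ol | CC(C)(C)[Si](C)(C)OC[C@H](O)[C@@H](C)C=C | intermediate
10 | (2R,3S)-1-(tert-butyldimethylsilyloxy)-3-methylpent-4-en-2-yl acrylate | CC(C)(C)[Si](C)(C)OC[C@H](OC(=O)C=C)[C@@H](C)C=C | intermediate
11 | (5S,6R)-6-[(tert-butyldimethylsilyloxy)methyl]-5-methyl-5,6-dihydro-2H-pyran-2-one | CC(C)(C)[Si](C)(C)OC[C@@H]1OC(=O)C=C[C@@H]1C | intermediate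
12 | (5S,6R)-6-[(tert-butyldimethylsilyloxy)methyl]-5-methyl-5,6-dihydro-2H-pyran-2-ol (lactol, anomer mixture) | CC(C)(C)[Si](C)(C)OC[C@@H]1OC(O)C=C[C@@H]1C | intermediate
13 | tert-butyl{[(2R,3S,6R)-6-isopropoxy-3-methyl-3,6-dihydro-2H-pyran-2-yl]methoxy}dimethylsilane | CC(C)(C)[Si](C)(C)OC[C@@H]1O[C@@H](OC(C)C)C=C[C@@H]1C | intermediate
14 | [(2R,3S,6R)-6-isopropoxy-3-methyl-3,6-dihydro-2H-pyran-2-yl]methanol | OC[C@@H]1O[C@@H](OC(C)C)C=C[C@@H]1C | intermediate
15 | (2R,3S,6R)-6-isopropoxy-3-methyl-3,6-dihydro-2H-pyran-2-carbaldehyde | O=C[C@@H]1O[C@@H](OC(C)C)C=C[C@@H]1C | intermediate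
16 | tert-butyl{[(3Z,5E)-4-ethyl-6-[(2S,3S,6R)-6-isopropoxy-3-methyl-3,6-dihydro-2H-pyran-2-yl]hexa-3,5-dienyl]oxy}dimethylsilane | CCC(=C/CCO[Si](C)(C)C(C)(C)C)/C=C/[C@@H]1O[C@@H](OC(C)C)C=C[C@@H]1C | intermediate
17 | (3Z,5E)-4-ethyl-6-[(2S,3S,6R)-6-isopropoxy-3-methyl-3,6-dihydro-2H-pyran-2-yl]hexa-3,5-dien-1-ol | CCC(=C/CCO)/C=C/[C@@H]1O[C@@H](OC(C)C)C=C[C@@H]1C | intermediate
18 | (3Z,5E)-4-ethyl-6-[(2S,3S,6R)-6-isopropoxy-3-methyl-3,6-dihydro-2H-pyran-2-yl]hexa-3,5-dienal | CCC(=C/CC=O)/C=C/[C@@H]1O[C@@H](OC(C)C)C=C[C@@H]1C | intermediate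
19 | (3Z,5E)-4-ethyl-6-[(2S,3S,6R)-6-isopropoxy-3-methyl-3,6-dihydro-2H-pyran-2-yl]hexa-3,5-dienoic acid (fragment A) | CCC(=C/CC(=O)O)/C=C/[C@@H]1O[C@@H](OC(C)C)C=C[C@@H]1C | intermediate
20 | 3-methylbut-2-en-1-ol (prenol) | CC(C)=CCO | starting material
21 | tert-butyldimethyl(3-methylbut-2-enyloxy)silane | CC(C)=CCO[Si](C)(C)C(C)(C)C | intermediate
22 | (E)-4-(tert-butyldimethylsilyloxy)-2-methylbut-2-en-1-ol | OC/C(C)=C/CO[Si](C)(C)C(C)(C)C | intermediate
23 | (E)-1-bromo-4-(tert-butyldimethylsilyloxy)-2-methylbut-2-ene | BrC/C(C)=C/CO[Si](C)(C)C(C)(C)C | intermediate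
24 | (R)-4-benzyl-3-propionyloxazolidin-2-one | CCC(=O)N1[C@H](Cc2ccccc2)COC1=O | starting material
25 | (R)-4-benzyl-3-[(2S,4E)-6-(tert-butyldimethylsilyloxy)-2,4-dimethylhex-4-enoyl]oxazolidin-2-one | O=C(N1[C@H](Cc2ccccc2)COC1=O)[C@@H](C)C/C(C)=C/CO[Si](C)(C)C(C)(C)C | intermediate
26 | (2S,4E)-6-(tert-butyldimethylsilyloxy)-2,4-dimethylhex-4-en-1-ol | OC[C@@H](C)C/C(C)=C/CO[Si](C)(C)C(C)(C)C | intermediate
27 | (2S,4E)-6-(tert-butyldimethylsilyloxy)-2,4-dimethylhex-4-enal | O=C[C@@H](C)C/C(C)=C/CO[Si](C)(C)C(C)(C)C | intermediate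
28 | (S)-4-benzyl-3-propionyloxazolidin-2-one | CCC(=O)N1[C@@H](Cc2ccccc2)COC1=O | starting material
29 | (S)-4-benzyl-3-[(2S,3R,4S,6E)-8-(tert-butyldimethylsilyloxy)-3-hydroxy-2,4,6-trimethyloct-6-enoyl]oxazolidin-2-one | O=C(N1[C@@H](Cc2ccccc2)COC1=O)[C@@H](C)[C@H](O)[C@@H](C)C/C(C)=C/CO[Si](C)(C)C(C)(C)C | intermediate
30 | (S)-4-benzyl-3-[(2S,3R,4S,6E)-3,8-bis(tert-butyldimethylsilyloxy)-2,4,6-trimethyloct-6-enoyl]oxazolidin-2-one | O=C(N1[C@@H](Cc2ccccc2)COC1=O)[C@@H](C)[C@H](O[Si](C)(C)C(C)(C)C)[C@@H](C)C/C(C)=C/CO[Si](C)(C)C(C)(C)C | intermediate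
31 | (2R,3R,4S,6E)-3,8-bis(tert-butyldimethylsilyloxy)-2,4,6-trimethyloct-6-en-1-ol | OC[C@@H](C)[C@H](O[Si](C)(C)C(C)(C)C)[C@@H](C)C/C(C)=C/CO[Si](C)(C)C(C)(C)C | intermediate
32 | (2S,3R,4S,6E)-3,8-bis(tert-butyldimethylsilyloxy)-2,4,6-trimethyloct-6-enal | O=C[C@@H](C)[C@H](O[Si](C)(C)C(C)(C)C)[C@@H](C)C/C(C)=C/CO[Si](C)(C)C(C)(C)C | intermediate
33 | (R)-4-benzyloxazolidin-2-one | O=C1N[C@H](Cc2ccccc2)CO1 | starting material
34 | (R)-4-benzyl-3-[(E)-but-2-enoyl]oxazolidin-2-one | C/C=C/C(=O)N1[C@H](Cc2ccccc2)COC1=O | intermediate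
35 | (R)-4-benzyl-3-[(2R,3S,4R,5R,6S,8E)-5,10-bis(tert-butyldimethylsilyloxy)-2-ethenyl-3-hydroxy-4,6,8-trimethyldec-8-enoyl]oxazolidin-2-one | C=C[C@@H](C(=O)N1[C@H](Cc2ccccc2)COC1=O)[C@@H](O)[C@@H](C)[C@H](O[Si](C)(C)C(C)(C)C)[C@@H](C)C/C(C)=C/CO[Si](C)(C)C(C)(C)C | intermediate
36 | (2S,3R,4R,5R,6S,8E)-5,10-bis(tert-butyldimethylsilyloxy)-2-ethenyl-4,6,8-trimethyldec-8-ene-1,3-diol | C=C[C@@H](CO)[C@@H](O)[C@@H](C)[C@H](O[Si](C)(C)C(C)(C)C)[C@@H](C)C/C(C)=C/CO[Si](C)(C)C(C)(C)C | intermediate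
37 | (2S,3R,4R,5R,6S,8E)-1,5,10-tris(tert-butyldimethylsilyloxy)-2-ethenyl-4,6,8-trimethyldec-8-en-3-ol | C=C[C@@H](CO[Si](C)(C)C(C)(C)C)[C@@H](O)[C@@H](C)[C@H](O[Si](C)(C)C(C)(C)C)[C@@H](C)C/C(C)=C/CO[Si](C)(C)C(C)(C)C | intermediate
38 | triethylsilyl ether of 37 at C17 (C15–C24, terminal C15 vinyl, 16-CH2OTBS, 17-OTES, 19-OTBS, 24-OTBS) | C=C[C@@H](CO[Si](C)(C)C(C)(C)C)[C@@H](O[Si](CC)(CC)CC)[C@@H](C)[C@H](O[Si](C)(C)C(C)(C)C)[C@@H](C)C/C(C)=C/CO[Si](C)(C)C(C)(C)C | intermediate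
39 | (14E,22E)-C13–C24 enal (CHO = C13, 14-methyl, 16-CH2OTBS, 17-OTES, 19-OTBS, 24-OTBS) | O=C/C(C)=C/[C@@H](CO[Si](C)(C)C(C)(C)C)[C@@H](O[Si](CC)(CC)CC)[C@@H](C)[C@H](O[Si](C)(C)C(C)(C)C)[C@@H](C)C/C(C)=C/CO[Si](C)(C)C(C)(C)C | intermediate
40 | fragment B, (13S,14E,22E)-C11–C24 bis-allylic alcohol (vinyl and OH on C13, 16-CH2OTBS, 17-OTES, 19-OTBS, 24-OTBS) | C=C[C@H](O)/C(C)=C/[C@@H](CO[Si](C)(C)C(C)(C)C)[C@@H](O[Si](CC)(CC)CC)[C@@H](C)[C@H](O[Si](C)(C)C(C)(C)C)[C@@H](C)C/C(C)=C/CO[Si](C)(C)C(C)(C)C | intermediate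
41 | ester of acid 19 with the C13 hydroxyl of 40 | CCC(=C/CC(=O)O[C@@H](C=C)/C(C)=C/[C@@H](CO[Si](C)(C)C(C)(C)C)[C@@H](O[Si](CC)(CC)CC)[C@@H](C)[C@H](O[Si](C)(C)C(C)(C)C)[C@@H](C)C/C(C)=C/CO[Si](C)(C)C(C)(C)C)/C=C/[C@@H]1O[C@@H](OC(C)C)C=C[C@@H]1C | intermediate
42 | trimethylsilyl ketene acetal of 41 (C10=C(OSiMe3)–O–C13, C9 cis to the O–C13 oxygen) | CCC(=C/C=C(/O[Si](C)(C)C)O[C@@H](C=C)/C(C)=C/[C@@H](CO[Si](C)(C)C(C)(C)C)[C@@H](O[Si](CC)(CC)CC)[C@@H](C)[C@H](O[Si](C)(C)C(C)(C)C)[C@@H](C)C/C(C)=C/CO[Si](C)(C)C(C)(C)C)/C=C/[C@@H]1O[C@@H](OC(C)C)C=C[C@@H]1C | intermediate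
43 | trimethylsilyl ester of 44 | CCC(=C/[C@H](C(=O)O[Si](C)(C)C)C/C=C/C(C)=C/[C@@H](CO[Si](C)(C)C(C)(C)C)[C@@H](O[Si](CC)(CC)CC)[C@@H](C)[C@H](O[Si](C)(C)C(C)(C)C)[C@@H](C)C/C(C)=C/CO[Si](C)(C)C(C)(C)C)/C=C/[C@@H]1O[C@@H](OC(C)C)C=C[C@@H]1C | intermediate
44 | coupled C1–C24 acid: kazusamycin skeleton with CO2H in place of the C10 methyl (10R; 6E,8Z,12E,14E,22E; 1-O-isopropyl lactol acetal, 16-CH2OTBS, 17-OTES, 19-OTBS, 24-OTBS) | CCC(=C/[C@H](C(=O)O)C/C=C/C(C)=C/[C@@H](CO[Si](C)(C)C(C)(C)C)[C@@H](O[Si](CC)(CC)CC)[C@@H](C)[C@H](O[Si](C)(C)C(C)(C)C)[C@@H](C)C/C(C)=C/CO[Si](C)(C)C(C)(C)C)/C=C/[C@@H]1O[C@@H](OC(C)C)C=C[C@@H]1C | intermediate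
45 | C10 hydroxymethyl compound (CH2OH in place of the C10 methyl, otherwise as 44) | CCC(=C/[C@H](CO)C/C=C/C(C)=C/[C@@H](CO[Si](C)(C)C(C)(C)C)[C@@H](O[Si](CC)(CC)CC)[C@@H](C)[C@H](O[Si](C)(C)C(C)(C)C)[C@@H](C)C/C(C)=C/CO[Si](C)(C)C(C)(C)C)/C=C/[C@@H]1O[C@@H](OC(C)C)C=C[C@@H]1C | intermediate
46 | C10 (methanesulfonyloxy)methyl compound | CCC(=C/[C@H](COS(C)(=O)=O)C/C=C/C(C)=C/[C@@H](CO[Si](C)(C)C(C)(C)C)[C@@H](O[Si](CC)(CC)CC)[C@@H](C)[C@H](O[Si](C)(C)C(C)(C)C)[C@@H](C)C/C(C)=C/CO[Si](C)(C)C(C)(C)C)/C=C/[C@@H]1O[C@@H](OC(C)C)C=C[C@@H]1C | intermediate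
47 | C10 methyl compound (1-O-isopropyl lactol acetal, 16-CH2OTBS, 17-OTES, 19-OTBS, 24-OTBS) | CCC(=C/[C@H](C)C/C=C/C(C)=C/[C@@H](CO[Si](C)(C)C(C)(C)C)[C@@H](O[Si](CC)(CC)CC)[C@@H](C)[C@H](O[Si](C)(C)C(C)(C)C)[C@@H](C)C/C(C)=C/CO[Si](C)(C)C(C)(C)C)/C=C/[C@@H]1O[C@@H](OC(C)C)C=C[C@@H]1C | intermediate
48 | lactol with free C17 hydroxyl (anomer mixture; 16-CH2OTBS, 19-OTBS, 24-OTBS) | CCC(=C/[C@H](C)C/C=C/C(C)=C/[C@@H](CO[Si](C)(C)C(C)(C)C)[C@@H](O)[C@@H](C)[C@H](O[Si](C)(C)C(C)(C)C)[C@@H](C)C/C(C)=C/CO[Si](C)(C)C(C)(C)C)/C=C/[C@@H]1OC(O)C=C[C@@H]1C | intermediate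
49 | δ-lactone C17 ketone (16-CH2OTBS, 19-OTBS, 24-OTBS) | CCC(=C/[C@H](C)C/C=C/C(C)=C/[C@@H](CO[Si](C)(C)C(C)(C)C)C(=O)[C@@H](C)[C@H](O[Si](C)(C)C(C)(C)C)[C@@H](C)C/C(C)=C/CO[Si](C)(C)C(C)(C)C)/C=C/[C@@H]1OC(=O)C=C[C@@H]1C | intermediate
50 | kazusamycin A C24 alcohol (CH2OH in place of CO2H) | CCC(=C/[C@H](C)C/C=C/C(C)=C/[C@@H](CO)C(=O)[C@@H](C)[C@H](O)[C@@H](C)C/C(C)=C/CO)/C=C/[C@@H]1OC(=O)C=C[C@@H]1C | intermediate
51 | kazusamycin A C24 aldehyde | CCC(=C/[C@H](C)C/C=C/C(C)=C/[C@@H](CO)C(=O)[C@@H](C)[C@H](O)[C@@H](C)C/C(C)=C/C=O)/C=C/[C@@H]1OC(=O)C=C[C@@H]1C | intermediate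
52 | kazusamycin A | CCC(=C/[C@H](C)C/C=C/C(C)=C/[C@@H](CO)C(=O)[C@@H](C)[C@H](O)[C@@H](C)C/C(C)=C/C(=O)O)/C=C/[C@@H]1OC(=O)C=C[C@@H]1C | target

**Step count and risks**

Total step count: 42. Longest linear sequence: 26 steps (steps 16–25 and 27–42).

Steps most likely to fail:

1. Step 34 (Ireland–Claisen union). What may go wrong: loss of control over the ketene acetal geometry of the α-alkenyl ester, which would erode the configuration at C10; leakage of the rearrangement through the C14=C15 arm; ionisation or β-elimination of the bis-allylic ester before silylation. Fallback, setting out from 40 and returning at 47: the C10–C11 bond is made by a simple propionate Claisen and the left half is attached afterwards by olefinations. Alcohol 40 is acylated with propionic anhydride (DMAP, Et3N, CH2Cl2) to propionate F1. Enolisation under conditions that favour the other enolate geometry (LiN(i-Pr)2, THF–DMPU, Me3SiCl, −78 °C → rt), which the same chair analysis requires once the methyl is the enolate substituent, and rearrangement give the 2-methyl acid F2 with the C10 methyl already in place. LiAlH4 gives alcohol F3 and Dess–Martin oxidation aldehyde F4. Still–Gennari olefination with phosphonate 2 gives (Z)-enoate F5, i-Bu2AlH allylic alcohol F6, CBr4/PPh3 bromide F7 and PBu3 phosphonium salt F8. Wittig reaction of F8 with aldehyde 15 (KOt-Bu, toluene) gives 47.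

2. Step 32 (asymmetric vinylation). What may go wrong: insufficient facial control by the zinc–amino alcohol catalyst on the hindered α-methyl enal, so that C13 epimers form and would be transferred into C10. Fallback, setting out from 39 and returning at 40: the C13 centre is set by a Sharpless epoxidation instead. Horner–Wadsworth–Emmons reaction of 39 with triethyl phosphonoacetate (LiCl, DBU, MeCN) gives dienoate F9 and i-Bu2AlH dienol F10. Sharpless epoxidation (Ti(O-i-Pr)4, D-(−)-diethyl tartrate, t-BuOOH, 4 Å sieves, CH2Cl2, −20 °C) epoxidises only the allylic-alcohol alkene C12=C13 and gives epoxy alcohol F11. I2/PPh3/imidazole gives epoxy iodide F12, and zinc dust in ethanol opens the ring reductively to the (13S)-vinyl carbinol 40.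

3. Step 31 (cross-metathesis). What may go wrong: slow turnover at the allylically branched terminal alkene, so that catalyst decay and methacrolein self-metathesis outrun the cross reaction. Fallback, setting out from aldehyde 32 (with auxiliary 33) and returning at 39: C15 is brought in as an oxygenated carbon and the C14=C15 alkene is made by a Wittig reaction. Auxiliary 33 is acylated with 3-(4-methoxybenzyloxy)propanoic acid (pivaloyl chloride, Et3N; lithiated 33) to imide F13. Its boron enolate (Bu2BOTf, i-Pr2NEt) adds to 32 in an Evans syn-aldol reaction to give adduct F14. LiBH4 gives diol F15, TBSCl/imidazole primary silyl ether F16 and TESOTf/2,6-lutidine the C17 triethylsilyl ether F17. DDQ (CH2Cl2, pH 7 buffer) removes the 4-methoxybenzyl group to give alcohol F18, and Dess–Martin oxidation gives the C15 aldehyde F19. Wittig reaction of F19 with 2-(triphenylphosphoranylidene)propanal (toluene, 80 °C) gives the (E)-enal 39.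

**Further compounds**

F1 | step 34 | propionate of 40 at the C13 oxygen | CCC(=O)O[C@@H](C=C)/C(C)=C/[C@@H](CO[Si](C)(C)C(C)(C)C)[C@@H](O[Si](CC)(CC)CC)[C@@H](C)[C@H](O[Si](C)(C)C(C)(C)C)[C@@H](C)C/C(C)=C/CO[Si](C)(C)C(C)(C)C
F2 | step 34 | C9–C24 acid (CO2H = C9, C10 methyl in place, 12E,14E) | OC(=O)[C@H](C)C/C=C/C(C)=C/[C@@H](CO[Si](C)(C)C(C)(C)C)[C@@H](O[Si](CC)(CC)CC)[C@@H](C)[C@H](O[Si](C)(C)C(C)(C)C)[C@@H](C)C/C(C)=C/CO[Si](C)(C)C(C)(C)C
F3 | step 34 | C9–C24 primary alcohol | OC[C@H](C)C/C=C/C(C)=C/[C@@H](CO[Si](C)(C)C(C)(C)C)[C@@H](O[Si](CC)(CC)CC)[C@@H](C)[C@H](O[Si](C)(C)C(C)(C)C)[C@@H](C)C/C(C)=C/CO[Si](C)(C)C(C)(C)C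
F4 | step 34 | C9–C24 aldehyde | O=C[C@H](C)C/C=C/C(C)=C/[C@@H](CO[Si](C)(C)C(C)(C)C)[C@@H](O[Si](CC)(CC)CC)[C@@H](C)[C@H](O[Si](C)(C)C(C)(C)C)[C@@H](C)C/C(C)=C/CO[Si](C)(C)C(C)(C)C
F5 | step 34 | methyl (8Z)-C7–C24 enoate (ester carbon = C7, ethyl on C8) | CC/C(=C/[C@H](C)C/C=C/C(C)=C/[C@@H](CO[Si](C)(C)C(C)(C)C)[C@@H](O[Si](CC)(CC)CC)[C@@H](C)[C@H](O[Si](C)(C)C(C)(C)C)[C@@H](C)C/C(C)=C/CO[Si](C)(C)C(C)(C)C)C(=O)OC
F6 | step 34 | (8Z)-C7–C24 allylic alcohol | CC/C(=C/[C@H](C)C/C=C/C(C)=C/[C@@H](CO[Si](C)(C)C(C)(C)C)[C@@H](O[Si](CC)(CC)CC)[C@@H](C)[C@H](O[Si](C)(C)C(C)(C)C)[C@@H](C)C/C(C)=C/CO[Si](C)(C)C(C)(C)C)CO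
F7 | step 34 | (8Z)-C7–C24 allylic bromide | CC/C(=C/[C@H](C)C/C=C/C(C)=C/[C@@H](CO[Si](C)(C)C(C)(C)C)[C@@H](O[Si](CC)(CC)CC)[C@@H](C)[C@H](O[Si](C)(C)C(C)(C)C)[C@@H](C)C/C(C)=C/CO[Si](C)(C)C(C)(C)C)CBr
F8 | step 34 | (8Z)-C7–C24 tributylphosphonium bromide | CC/C(=C/[C@H](C)C/C=C/C(C)=C/[C@@H](CO[Si](C)(C)C(C)(C)C)[C@@H](O[Si](CC)(CC)CC)[C@@H](C)[C@H](O[Si](C)(C)C(C)(C)C)[C@@H](C)C/C(C)=C/CO[Si](C)(C)C(C)(C)C)C[P+](CCCC)(CCCC)CCCC.[Br-]
F9 | step 32 | ethyl (12E,14E)-C11–C24 dienoate (ester carbon = C11) | CCOC(=O)/C=C/C(C)=C/[C@@H](CO[Si](C)(C)C(C)(C)C)[C@@H](O[Si](CC)(CC)CC)[C@@H](C)[C@H](O[Si](C)(C)C(C)(C)C)[C@@H](C)C/C(C)=C/CO[Si](C)(C)C(C)(C)C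
F10 | step 32 | (12E,14E)-C11–C24 dienol | OC/C=C/C(C)=C/[C@@H](CO[Si](C)(C)C(C)(C)C)[C@@H](O[Si](CC)(CC)CC)[C@@H](C)[C@H](O[Si](C)(C)C(C)(C)C)[C@@H](C)C/C(C)=C/CO[Si](C)(C)C(C)(C)C
F11 | step 32 | trans-12,13-epoxy alcohol (C11 OH) | OC[C@H]1O[C@@H]1/C(C)=C/[C@@H](CO[Si](C)(C)C(C)(C)C)[C@@H](O[Si](CC)(CC)CC)[C@@H](C)[C@H](O[Si](C)(C)C(C)(C)C)[C@@H](C)C/C(C)=C/CO[Si](C)(C)C(C)(C)C
F12 | step 32 | trans-12,13-epoxy iodide (C11 I) | IC[C@H]1O[C@@H]1/C(C)=C/[C@@H](CO[Si](C)(C)C(C)(C)C)[C@@H](O[Si](CC)(CC)CC)[C@@H](C)[C@H](O[Si](C)(C)C(C)(C)C)[C@@H](C)C/C(C)=C/CO[Si](C)(C)C(C)(C)C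
F13 | step 31 | (R)-4-benzyl-3-[3-(4-methoxybenzyloxy)propanoyl]oxazolidin-2-one | COc1ccc(COCCC(=O)N2[C@H](Cc3ccccc3)COC2=O)cc1
F14 | step 31 | Evans syn-aldol adduct of F13 with 32 (C15 as CH2O-4-methoxybenzyl) | COc1ccc(COC[C@@H](C(=O)N2[C@H](Cc3ccccc3)COC2=O)[C@@H](O)[C@@H](C)[C@H](O[Si](C)(C)C(C)(C)C)[C@@H](C)C/C(C)=C/CO[Si](C)(C)C(C)(C)C)cc1
F15 | step 31 | 1,3-diol from F14 (16-CH2OH, 17-OH) | COc1ccc(COC[C@@H](CO)[C@@H](O)[C@@H](C)[C@H](O[Si](C)(C)C(C)(C)C)[C@@H](C)C/C(C)=C/CO[Si](C)(C)C(C)(C)C)cc1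
F16 | step 31 | primary TBS ether of F15 | COc1ccc(COC[C@@H](CO[Si](C)(C)C(C)(C)C)[C@@H](O)[C@@H](C)[C@H](O[Si](C)(C)C(C)(C)C)[C@@H](C)C/C(C)=C/CO[Si](C)(C)C(C)(C)C)cc1
F17 | step 31 | C17 triethylsilyl ether of F16 | COc1ccc(COC[C@@H](CO[Si](C)(C)C(C)(C)C)[C@@H](O[Si](CC)(CC)CC)[C@@H](C)[C@H](O[Si](C)(C)C(C)(C)C)[C@@H](C)C/C(C)=C/CO[Si](C)(C)C(C)(C)C)cc1
F18 | step 31 | C15 primary alcohol | OC[C@@H](CO[Si](C)(C)C(C)(C)C)[C@@H](O[Si](CC)(CC)CC)[C@@H](C)[C@H](O[Si](C)(C)C(C)(C)C)[C@@H](C)C/C(C)=C/CO[Si](C)(C)C(C)(C)C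
F19 | step 31 | C15 aldehyde | O=C[C@@H](CO[Si](C)(C)C(C)(C)C)[C@@H](O[Si](CC)(CC)CC)[C@@H](C)[C@H](O[Si](C)(C)C(C)(C)C)[C@@H](C)C/C(C)=C/CO[Si](C)(C)C(C)(C)C
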